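(The constants stand for no real mixture; no experiment stands behind them.)

Weigh the ratio of growth to side reaction, 150 M⁻¹ min⁻¹ × [living end] over 0.89 M⁻¹ min⁻¹ × [monomer in chains]. Both steps are first order in free monomer, so [free monomer] cancels out of this selectivity factor, and the contest can be reckoned without a clock.

    crystals ⇌ monomer in chains, rate k1*(cs1 - [monomer in chains]) while solid is left; crystals form when [monomer in chains] > cs1 (cs1 = 0.12 M, k1 = 0.83 min⁻¹)
    free monomer + monomer in chains → side product (k2 = 0.89 M⁻¹ min⁻¹)
    free monomer + living end → monomer in chains + living end, rate k3*[living end]*[free monomer] (k3 = 150 M⁻¹ min⁻¹)
    free monomer + initiator → living end + monomer in chains (k4 = 0.67 M⁻¹ min⁻¹)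

free monomer 0.35 M; initiator 7.0 mM; time 4.0 h

- at 4.0 h, what has stopped the reaction, if anything has (all of the free monomer has reacted / no working catalyst is left / it is still moving)
- part of the free monomer gone at 4.0 h
- the monomer in chains standing at 4.0 h, as a percentage of the free monomer charged
- the side product standing at 4.0 h, as a percentage of the free monomer charged

- in percentages every species weighs as the free monomer in it: one side product counts as two
- for monomer in chains the crystals are counted in
- as a solid, counted per litre of solution: crystals
- the reaction counts as stopped when no species that holds the free monomer changes by six tenths of a point or more over the second half of the time
- run time (flask): 4.0 h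

1. Measure progress by exposure, the running time integral of [free monomer].

2. Take the first extreme: dissolved [monomer in chains] stays at zero, so no side product forms. Hold the initiator at its charge. Then [living end] grows in step with exposure, and growth consumes the charge at an exposure of 59.9 M·s.

3. Divide that exposure by the charge: this gives 2.85 min, far shorter than 4.0 h. It is a lower bound on the time free monomer takes, since it holds free monomer at its charge, and the real fall takes longer. I commit to full conversion, free monomer being the limiting reagent, with 51.3% of the initiator remaining.

4. Take the second extreme: dissolved [monomer in chains] stands at 0.12 M from the start. Each side product counts double, so its share is 60.9%.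

5. Put the first answer back in. Dissolved chains climb with the square of exposure and reach solubility at 35.0 M·s, before the end, averaging a third of 0.12 M on the way. Crystals then hold them near solubility, since crystallising takes 1.20 min, less than the fall of free monomer. My side product comes to 37.1%, leaving 62.9% in chains. Two neglected effects pull opposite ways: side product diverts free monomer, and falling initiator slows growth.

The forecast says all of the free monomer has reacted, with 100% conversion, 64% in chains (56% to 72%) and 36% side product (28% to 44%). Its ground is that dissolved chain monomer “sits at or a little above its 0.12 M solubility”.

The flask gives all of the free monomer has reacted: 100% conversion, 62.9% in chains, 37.1% side product. Initiator stands at 51% of its charge at 4.00 h, against the 51.3% reckoned from exposure. Now use exposure on the neighbour charged with 0.0018 M of initiator. Its exposure is 118 M·s, larger than this flask's, which puts its remaining initiator at 26.8%. That neighbour holds 26%.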